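**Retrosynthetic overview**

1. Ring locants: C1 = C(CH3)(CH=CH2), C2 = CH2, C3 = CH–O-acyl, C4 = CH–C(=CH2)CO2H, C5 = CH–OH, C6 = CH–C(=CH2)CH2OH. Endgame: the C3 ester comes from site-selective acylation of a C3,C5-diol with a phosphonopropionic acid and a Z-selective HWE olefination with acetoxyacetaldehyde; the tert-butyl ester and silyl ether are removed last.
2. Key disconnection: ring bonds C3–C4 and C5–C6, made together by a head-to-tail double allylboration. Enabling feature: O–C3–C4–C(=CH2)CO2H and O–C5–C6–C(=CH2)CH2OH are two homoallylic alcohols (a ring C–O carbon next to a ring CH bearing an exocyclic 1,1-disubstituted alkene), each the retron of an aldehyde plus a 2-substituted allylboronate.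
3. C4 unit (C6–C1–C2–C3): an acyclic aldehyde–allylboronate. C1 is set by copper-catalysed enantioselective allylic substitution with a cis-1,2-diborylalkene, and the remaining boron is homologated to a CH2B group cis to C1.
4. C2 unit (C4–C5 with the acrylate): tert-butyl 2-(borylmethyl)-4,4-diethoxybut-2-enoate from 3,3-diethoxypropyne.
5. Ring order: the cyclohexane is the only ring and is closed in the key step (C3–C4 first, intermolecular; C5–C6 second, ring-closing).

Key step: step 10

Remark: the target SMILES is read as C1 S, C3 S, C4 S, C5 S, C6 R in the ring locants above, so the C1 methyl, C6 side chain, C5–OH and C4 acrylate lie on one face and the C1 vinyl and C3–O on the other; Bpin = 4,4,5,5-tetramethyl-1,3,2-dioxaborolan-2-yl.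

**Route**

Step 1
Reactants: 1 tert-butyl(but-3-yn-1-yloxy)dimethylsilane
Product: 2 (2E)-5-[(tert-butyldimethylsilyl)oxy]-3-methylpent-2-en-1-ol
Conditions: Me3Al, Cp2ZrCl2 (20 mol %), CH2Cl2, 0 °C → rt; then n-BuLi, THF, −78 °C; (CH2O)n, −78 °C → rt
Reagents that add atoms: trimethylaluminium, C[Al](C)C; formaldehyde (as paraformaldehyde), C=O
Why: Negishi carboalumination adds CH3 and aluminium syn across the alkyne (aluminium terminal), and the alanate should add to formaldehyde with retention, so the E alkene (CH2OH cis to CH3) is expected.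

Step 2
Reactants: 2 (2E)-5-[(tert-butyldimethylsilyl)oxy]-3-methylpent-2-en-1-ol
Product: 3 diethyl (2E)-5-[(tert-butyldimethylsilyl)oxy]-3-methylpent-2-en-1-yl phosphate
Conditions: ClP(O)(OEt)2, Et3N, DMAP (cat.), CH2Cl2, 0 °C
Reagents that add atoms: diethyl chlorophosphate, CCOP(=O)(Cl)OCC
Why: O-phosphorylation of the primary allylic alcohol should proceed without touching the alkene geometry.

Step 3
Reactants: 4 tert-butyldiphenyl(prop-2-yn-1-yloxy)silane
Product: 5 tert-butyl{[(2E)-2,3-bis(Bpin)prop-2-en-1-yl]oxy}diphenylsilane (the two boryl groups cis)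
Conditions: B2pin2, Pt(PPh3)4 (3 mol %), DMF, 80 °C
Reagents that add atoms: bis(pinacolato)diboron, CC1(C)OB(OC1(C)C)B1OC(C)(C)C(C)(C)O1
Why: platinum-catalysed diboration of a terminal alkyne is a syn addition, so the cis-1,2-diborylalkene should form.

Step 4
Reactants: 3 diethyl (2E)-5-[(tert-butyldimethylsilyl)oxy]-3-methylpent-2-en-1-yl phosphate; 5 tert-butyl{[(2E)-2,3-bis(Bpin)prop-2-en-1-yl]oxy}diphenylsilane
Product: 6 tert-butyl({(3S,4E)-6-[(tert-butyldiphenylsilyl)oxy]-3-ethenyl-3-methyl-5-(Bpin)hex-4-en-1-yl}oxy)dimethylsilane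
Conditions: CuCl (5 mol %), chiral sulfonate-bearing imidazolinium salt (NHC precursor, 5.5 mol %), NaOMe (2 equiv), THF, 22 → 60 °C
Reagents that add atoms: none
Why: in this NHC–copper-catalysed enantioselective allylic substitution the less hindered terminal C–B bond of 5 should transmetalate, the alkenylcopper should attack the phosphate in the SN2' sense with retention of alkene geometry, and the ligand enantiomer is chosen so that the quaternary C1 centre forms as S.

Step 5
Reactants: 6 tert-butyl({(3S,4E)-6-[(tert-butyldiphenylsilyl)oxy]-3-ethenyl-3-methyl-5-(Bpin)hex-4-en-1-yl}oxy)dimethylsilane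
Product: 7 (3S,4E)-6-[(tert-butyldiphenylsilyl)oxy]-3-ethenyl-3-methyl-5-(Bpin)hex-4-en-1-ol
Conditions: CSA (10 mol %), MeOH/CH2Cl2, 0 °C
Reagents that add atoms: none
Why: acid-catalysed methanolysis should cleave the primary alkyl TBS ether much faster than the TBDPS ether, and the alkenylboronate is inert to it.

Step 6
Reactants: 7 (3S,4E)-6-[(tert-butyldiphenylsilyl)oxy]-3-ethenyl-3-methyl-5-(Bpin)hex-4-en-1-ol
Product: 8 (3S,4E)-5-{[(tert-butyldiphenylsilyl)oxy]methyl}-3-ethenyl-3-methyl-6-(Bpin)hex-4-en-1-ol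
Conditions: n-BuLi (1 equiv), THF, −78 °C; then BrCH2Cl, n-BuLi, −78 °C → rt
Reagents that add atoms: bromochloromethane, ClCBr
Why: in this Matteson homologation LiCH2Cl, generated in the presence of the lithium alkoxide of 7, should add to boron and the alkenyl group should migrate with loss of chloride and retention of geometry, giving the allylboronate whose CH2B is cis to C1.

Step 7
Reactants: 8 (3S,4E)-5-{[(tert-butyldiphenylsilyl)oxy]methyl}-3-ethenyl-3-methyl-6-(Bpin)hex-4-en-1-ol
Product: 9 (3S,4E)-5-{[(tert-butyldiphenylsilyl)oxy]methyl}-3-ethenyl-3-methyl-6-(Bpin)hex-4-enal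
Conditions: Dess–Martin periodinane, CH2Cl2, 0 °C → rt
Reagents that add atoms: none
Why: Dess–Martin oxidation should give the aldehyde, which cannot be allylated by its own boronate (a four-membered ring would result) and should react only slowly intermolecularly because the γ-carbon carries a cis tertiary alkyl group.

Step 8
Reactants: 10 3,3-diethoxyprop-1-yne
Product: 11 tert-butyl 4,4-diethoxybut-2-ynoate
Conditions: n-BuLi, THF, −78 °C; then Boc2O, −78 → 0 °C
Reagents that add atoms: di-tert-butyl dicarbonate, CC(C)(C)OC(=O)OC(=O)OC(C)(C)C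
Why: acylation of the lithium acetylide with the dicarbonate should give the tert-butyl ynoate.

Step 9
Reactants: 11 tert-butyl 4,4-diethoxybut-2-ynoate
Product: 12 tert-butyl (2Z)-4,4-diethoxy-2-[(Bpin)methyl]but-2-enoate
Conditions: i-Bu2AlH, HMPA, MeCu (10 mol %), THF, −50 °C; then ICH2Bpin, −50 → 0 °C
Reagents that add atoms: 2-(iodomethyl)-4,4,5,5-tetramethyl-1,3,2-dioxaborolane, ICB1OC(C)(C)C(C)(C)O1
Why: copper-catalysed conjugate hydroalumination delivers hydride to the β-carbon syn to aluminium, and C-alkylation of the α-aluminio enoate by the iodomethylboronate should occur cis to the β-hydrogen, which puts the diethoxymethyl group trans to CH2B (2Z).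

Step 10
Reactants: 9 (3S,4E)-5-{[(tert-butyldiphenylsilyl)oxy]methyl}-3-ethenyl-3-methyl-6-(Bpin)hex-4-enal; 12 tert-butyl (2Z)-4,4-diethoxy-2-[(Bpin)methyl]but-2-enoate
Product: 16 tert-butyl 2-[(1R,2S,3R,4S,6S)-3-{3-[(tert-butyldiphenylsilyl)oxy]prop-1-en-2-yl}-4-ethenyl-2,6-dihydroxy-4-methylcyclohexyl]prop-2-enoate, via borate acetal 13 (not isolated), via hydroxy aldehyde 14 (not isolated), via cyclohexyl borate 15 (not isolated)
Conditions: (R)-3,3'-bis(2,4,6-triisopropylphenyl)-1,1'-binaphthyl-2,2'-diyl hydrogen phosphate [(R)-TRIP, 5 mol %], 4 Å MS, toluene, −30 °C → rt; then THF, 1 M aq. HCl, 0 °C → rt; aq. NaHCO3 work-up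
Reagents that add atoms: water, O
Why: Proposed new method: the chiral phosphoric acid should activate the 2-alkoxycarbonyl allylboronate 12 for a chair-like (Zimmerman–Traxler) addition of its γ-carbon to the Re face of the aldehyde of 9 (C3–C4), and once aqueous acid has unmasked the C5 aldehyde the allylboronate retained from 9 should add intramolecularly through a second closed chair transition state (C5–C6), each allyl transposition leaving one of the two 1,1-disubstituted alkenes. The closest known reactions are the chiral-phosphoric-acid-catalysed allylboration of aldehydes with pinacol allylboronates, the stereospecific acid-promoted additions of 2-alkoxycarbonyl allylboronates that give γ-hydroxy-α-methylene esters, and intramolecular allylborations triggered by acetal hydrolysis in which a boronate with CH2B cis to the tether gives the cis-2-alkenylcyclohexanol; joining them into one head-to-tail double allylboration is new. The cyclohexane is closed in the 6-exo-trig sense onto the aldehyde carbon within a bicyclic chair–chair array. C3 is set by the catalyst (the (R) acid is chosen because the accepted model of the parent reaction exposes the Re face; the (S) acid would be used if the sense proved opposite), C4 by the geometry of 12 (diethoxymethyl trans to CH2B, hence anti), and C5 and C6 by the geometry of the ring-closing boronate (oxygen axial and cis to the C6 substituent) within the chair that keeps the C3 oxygen and the C4 acrylate equatorial, which places the C6 substituent cis to the C1 methyl. The step needs chemoselectivity between the two allylboron groups in the first stage and ring closure faster than epimerisation or dehydration of the β-hydroxy aldehyde; the first should be secured by the cis tertiary-alkyl γ-substituent of the boronate in 9, which would have to sit axial in any intermolecular transition state, and the second by the intramolecularity of the second addition.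

Step 11
Reactants: 17 tert-butyl 2-bromopropanoate (racemic)
Product: 18 tert-butyl 2-(diphenoxyphosphoryl)propanoate (racemic)
Conditions: (PhO)2P(O)H, Et3N, CH2Cl2, 0 °C → rt
Reagents that add atoms: diphenyl phosphite, O=[PH](Oc1ccccc1)Oc1ccccc1
Why: Michaelis–Becker alkylation of the phosphite anion with the α-bromo ester (SN2) should give the diaryl phosphonate.

Step 12
Reactants: 18 tert-butyl 2-(diphenoxyphosphoryl)propanoate
Product: 19 2-(diphenoxyphosphoryl)propanoic acid (racemic)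
Conditions: TFA, CH2Cl2, 0 °C → rt
Reagents that add atoms: none
Why: acidolysis of the tert-butyl ester (loss of isobutene) should leave the aryl phosphonate esters intact.

Step 13
Reactants: 16 tert-butyl 2-[(1R,2S,3R,4S,6S)-3-{3-[(tert-butyldiphenylsilyl)oxy]prop-1-en-2-yl}-4-ethenyl-2,6-dihydroxy-4-methylcyclohexyl]prop-2-enoate; 19 2-(diphenoxyphosphoryl)propanoic acid
Product: 20 tert-butyl 2-[(1S,2S,3R,4S,6S)-3-{3-[(tert-butyldiphenylsilyl)oxy]prop-1-en-2-yl}-6-{[2-(diphenoxyphosphoryl)propanoyl]oxy}-4-ethenyl-2-hydroxy-4-methylcyclohexyl]prop-2-enoate (both epimers at the phosphorus-bearing carbon)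
Conditions: EDC·HCl, DMAP (10 mol %), CH2Cl2, −20 → 0 °C
Reagents that add atoms: none
Why: Steglich-type esterification should take place at the equatorial C3–OH because the C5–OH is axial, flanked by the C4 and C6 substituents and syn-axial to the C1 methyl; the stereocentre next to phosphorus is lost in step 15.

Step 14
Reactants: 21 (2Z)-but-2-ene-1,4-diyl diacetate
Product: 22 2-oxoethyl acetate
Conditions: O3, CH2Cl2, −78 °C; then Me2S, −78 °C → rt
Reagents that add atoms: ozone, [O-][O+]=O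
Why: ozonolysis with reductive work-up should cleave the symmetrical alkene into two molecules of the aldehyde.

Step 15
Reactants: 20 tert-butyl 2-[(1S,2S,3R,4S,6S)-3-{3-[(tert-butyldiphenylsilyl)oxy]prop-1-en-2-yl}-6-{[2-(diphenoxyphosphoryl)propanoyl]oxy}-4-ethenyl-2-hydroxy-4-methylcyclohexyl]prop-2-enoate; 22 2-oxoethyl acetate
Product: 23 tert-butyl 2-[(1S,2S,3R,4S,6S)-6-{[(2Z)-4-(acetyloxy)-2-methylbut-2-enoyl]oxy}-3-{3-[(tert-butyldiphenylsilyl)oxy]prop-1-en-2-yl}-4-ethenyl-2-hydroxy-4-methylcyclohexyl]prop-2-enoate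
Conditions: NaH (1.05 equiv), THF, 0 °C; then 22, −78 → 0 °C
Reagents that add atoms: none
Why: in this Horner–Wadsworth–Emmons olefination the electron-poor aryloxy groups on phosphorus should make the kinetically formed adduct collapse before it equilibrates, which should give the Z-trisubstituted enoate (CH2OAc cis to the ester carbonyl); the phosphonate is far more acidic than the hindered C5–OH.

Step 16
Reactants: 23 tert-butyl 2-[(1S,2S,3R,4S,6S)-6-{[(2Z)-4-(acetyloxy)-2-methylbut-2-enoyl]oxy}-3-{3-[(tert-butyldiphenylsilyl)oxy]prop-1-en-2-yl}-4-ethenyl-2-hydroxy-4-methylcyclohexyl]prop-2-enoate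
Product: 25 2-[(1S,2S,3R,4S,6S)-6-{[(2Z)-4-(acetyloxy)-2-methylbut-2-enoyl]oxy}-4-ethenyl-2-hydroxy-3-(3-hydroxyprop-1-en-2-yl)-4-methylcyclohexyl]prop-2-enoic acid (target), via bis(trimethylsilyl) intermediate 24 (not isolated)
Conditions: TMSOTf, 2,6-lutidine, CH2Cl2, 0 °C; then HF·pyridine, pyridine, THF, 0 °C → rt; work-up at pH 5
Reagents that add atoms: none
Why: TMSOTf/2,6-lutidine should convert the tert-butyl ester into the trimethylsilyl ester (loss of isobutene) and silylate the C5–OH, and buffered HF·pyridine should then remove the TBDPS and trimethylsilyl groups without touching the acetate or the enoate ester and without the strong acid that would favour lactonisation between the C5–OH and the acrylic acid.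

**Compound list**

1 | tert-butyl(but-3-yn-1-yloxy)dimethylsilane | C#CCCO[Si](C)(C)C(C)(C)C | starting material
2 | (2E)-5-[(tert-butyldimethylsilyl)oxy]-3-methylpent-2-en-1-ol | OC/C=C(\C)CCO[Si](C)(C)C(C)(C)C | intermediate
3 | diethyl (2E)-5-[(tert-butyldimethylsilyl)oxy]-3-methylpent-2-en-1-yl phosphate | CCOP(=O)(OCC)OC/C=C(\C)CCO[Si](C)(C)C(C)(C)C | intermediate
4 | tert-butyldiphenyl(prop-2-yn-1-yloxy)silane | C#CCO[Si](c1ccccc1)(c1ccccc1)C(C)(C)C | starting material
5 | tert-butyl{[(2E)-2,3-bis(4,4,5,5-tetramethyl-1,3,2-dioxaborolan-2-yl)prop-2-en-1-yl]oxy}diphenylsilane | CC1(C)OB(/C=C(/CO[Si](c2ccccc2)(c2ccccc2)C(C)(C)C)B2OC(C)(C)C(C)(C)O2)OC1(C)C | intermediate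
6 | tert-butyl({(3S,4E)-6-[(tert-butyldiphenylsilyl)oxy]-3-ethenyl-3-methyl-5-(4,4,5,5-tetramethyl-1,3,2-dioxaborolan-2-yl)hex-4-en-1-yl}oxy)dimethylsilane | C=C[C@](C)(CCO[Si](C)(C)C(C)(C)C)/C=C(\B1OC(C)(C)C(C)(C)O1)CO[Si](c1ccccc1)(c1ccccc1)C(C)(C)C | intermediate
7 | (3S,4E)-6-[(tert-butyldiphenylsilyl)oxy]-3-ethenyl-3-methyl-5-(4,4,5,5-tetramethyl-1,3,2-dioxaborolan-2-yl)hex-4-en-1-ol | C=C[C@](C)(CCO)/C=C(\B1OC(C)(C)C(C)(C)O1)CO[Si](c1ccccc1)(c1ccccc1)C(C)(C)C | intermediate
8 | (3S,4E)-5-{[(tert-butyldiphenylsilyl)oxy]methyl}-3-ethenyl-3-methyl-6-(4,4,5,5-tetramethyl-1,3,2-dioxaborolan-2-yl)hex-4-en-1-ol | C=C[C@](C)(CCO)/C=C(\CB1OC(C)(C)C(C)(C)O1)CO[Si](c1ccccc1)(c1ccccc1)C(C)(C)C | intermediate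
9 | (3S,4E)-5-{[(tert-butyldiphenylsilyl)oxy]methyl}-3-ethenyl-3-methyl-6-(4,4,5,5-tetramethyl-1,3,2-dioxaborolan-2-yl)hex-4-enal | C=C[C@](C)(CC=O)/C=C(\CB1OC(C)(C)C(C)(C)O1)CO[Si](c1ccccc1)(c1ccccc1)C(C)(C)C | intermediate
10 | 3,3-diethoxyprop-1-yne | CCOC(OCC)C#C | starting material
11 | tert-butyl 4,4-diethoxybut-2-ynoate | CCOC(OCC)C#CC(=O)OC(C)(C)C | intermediate
12 | tert-butyl (2Z)-4,4-diethoxy-2-[(4,4,5,5-tetramethyl-1,3,2-dioxaborolan-2-yl)methyl]but-2-enoate | CCOC(OCC)/C=C(/CB1OC(C)(C)C(C)(C)O1)C(=O)OC(C)(C)C | intermediate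
13 | tert-butyl (3R,4S,6S,7E)-8-{[(tert-butyldiphenylsilyl)oxy]methyl}-3-(diethoxymethyl)-6-ethenyl-6-methyl-2-methylidene-9-(4,4,5,5-tetramethyl-1,3,2-dioxaborolan-2-yl)-4-[(4,4,5,5-tetramethyl-1,3,2-dioxaborolan-2-yl)oxy]non-7-enoate | C=C[C@](C)(C[C@H](OB1OC(C)(C)C(C)(C)O1)[C@@H](C(=C)C(=O)OC(C)(C)C)C(OCC)OCC)/C=C(\CB1OC(C)(C)C(C)(C)O1)CO[Si](c1ccccc1)(c1ccccc1)C(C)(C)C | intermediate
14 | tert-butyl (3R,4S,6S,7E)-8-{[(tert-butyldiphenylsilyl)oxy]methyl}-6-ethenyl-3-formyl-4-hydroxy-6-methyl-2-methylidene-9-(4,4,5,5-tetramethyl-1,3,2-dioxaborolan-2-yl)non-7-enoate | C=C[C@](C)(C[C@H](O)[C@@H](C(=C)C(=O)OC(C)(C)C)C=O)/C=C(\CB1OC(C)(C)C(C)(C)O1)CO[Si](c1ccccc1)(c1ccccc1)C(C)(C)C | intermediate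
15 | tert-butyl 2-[(1R,2S,3R,4S,6S)-3-{3-[(tert-butyldiphenylsilyl)oxy]prop-1-en-2-yl}-4-ethenyl-6-hydroxy-4-methyl-2-[(4,4,5,5-tetramethyl-1,3,2-dioxaborolan-2-yl)oxy]cyclohexyl]prop-2-enoate | C=C[C@]1(C)C[C@H](O)[C@@H](C(=C)C(=O)OC(C)(C)C)[C@@H](OB2OC(C)(C)C(C)(C)O2)[C@H]1C(=C)CO[Si](c2ccccc2)(c2ccccc2)C(C)(C)C | intermediate
16 | tert-butyl 2-[(1R,2S,3R,4S,6S)-3-{3-[(tert-butyldiphenylsilyl)oxy]prop-1-en-2-yl}-4-ethenyl-2,6-dihydroxy-4-methylcyclohexyl]prop-2-enoate | C=C[C@]1(C)C[C@H](O)[C@@H](C(=C)C(=O)OC(C)(C)C)[C@@H](O)[C@H]1C(=C)CO[Si](c2ccccc2)(c2ccccc2)C(C)(C)C | intermediate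
17 | tert-butyl 2-bromopropanoate (racemic) | CC(Br)C(=O)OC(C)(C)C | starting material
18 | tert-butyl 2-(diphenoxyphosphoryl)propanoate (racemic) | CC(C(=O)OC(C)(C)C)P(=O)(Oc1ccccc1)Oc1ccccc1 | intermediate
19 | 2-(diphenoxyphosphoryl)propanoic acid (racemic) | CC(C(=O)O)P(=O)(Oc1ccccc1)Oc1ccccc1 | intermediate
20 | tert-butyl 2-[(1S,2S,3R,4S,6S)-3-{3-[(tert-butyldiphenylsilyl)oxy]prop-1-en-2-yl}-6-{[2-(diphenoxyphosphoryl)propanoyl]oxy}-4-ethenyl-2-hydroxy-4-methylcyclohexyl]prop-2-enoate (both epimers at the phosphorus-bearing carbon) | C=C[C@]1(C)C[C@H](OC(=O)C(C)P(=O)(Oc2ccccc2)Oc2ccccc2)[C@@H](C(=C)C(=O)OC(C)(C)C)[C@@H](O)[C@H]1C(=C)CO[Si](c2ccccc2)(c2ccccc2)C(C)(C)C | intermediate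
21 | (2Z)-but-2-ene-1,4-diyl diacetate | CC(=O)OC/C=C\COC(C)=O | starting material
22 | 2-oxoethyl acetate | CC(=O)OCC=O | intermediate
23 | tert-butyl 2-[(1S,2S,3R,4S,6S)-6-{[(2Z)-4-(acetyloxy)-2-methylbut-2-enoyl]oxy}-3-{3-[(tert-butyldiphenylsilyl)oxy]prop-1-en-2-yl}-4-ethenyl-2-hydroxy-4-methylcyclohexyl]prop-2-enoate | C=C[C@]1(C)C[C@H](OC(=O)/C(C)=C\COC(C)=O)[C@@H](C(=C)C(=O)OC(C)(C)C)[C@@H](O)[C@H]1C(=C)CO[Si](c2ccccc2)(c2ccccc2)C(C)(C)C | intermediate
24 | trimethylsilyl 2-[(1R,2S,3R,4S,6S)-6-{[(2Z)-4-(acetyloxy)-2-methylbut-2-enoyl]oxy}-3-{3-[(tert-butyldiphenylsilyl)oxy]prop-1-en-2-yl}-4-ethenyl-4-methyl-2-[(trimethylsilyl)oxy]cyclohexyl]prop-2-enoate | C=C[C@]1(C)C[C@H](OC(=O)/C(C)=C\COC(C)=O)[C@@H](C(=C)C(=O)O[Si](C)(C)C)[C@@H](O[Si](C)(C)C)[C@H]1C(=C)CO[Si](c2ccccc2)(c2ccccc2)C(C)(C)C | intermediate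
25 | 2-[(1S,2S,3R,4S,6S)-6-{[(2Z)-4-(acetyloxy)-2-methylbut-2-enoyl]oxy}-4-ethenyl-2-hydroxy-3-(3-hydroxyprop-1-en-2-yl)-4-methylcyclohexyl]prop-2-enoic acid | C=C[C@]1(C)C[C@H](OC(=O)/C(C)=C\COC(C)=O)[C@@H](C(=C)C(=O)O)[C@@H](O)[C@H]1C(=C)CO | target

**Step count and risks**

Total step count: 16. Longest linear sequence: 10 steps (1, 2, 4, 5, 6, 7, 10, 13, 15, 16).

Steps most likely to fail:

1. Step 10 (Proposed new method). What may go wrong: intermolecular allylboration by the boronate of 9 in competition with 12 (oligomerisation), insufficient facial control by the acid at C3, or epimerisation and dehydration of the β-hydroxy aldehyde before the ring closes. Fallback with known chemistry, from 7 back to 16, in which the two bonds are made in separate operations and the ring-closing boronate is created only after the first bond exists: alcohol 7 would be oxidised (Dess–Martin periodinane) to the alkenylboronate aldehyde F1, which has no allylboron group. Thermal addition of 12 (toluene, 80 °C, the stereospecific uncatalysed addition of 2-alkoxycarbonyl allylboronates) and triethanolamine work-up would give the anti hydroxy acetal F2. The diastereomer with the wrong sense relative to C1 would be removed by chromatography, or suppressed by using the chiral acid of step 10. Silylation (Et3SiCl, imidazole, DMF) would give the triethylsilyl ether F3, and Matteson homologation (BrCH2Cl, n-BuLi, THF, −78 °C) would give the allylboronate F4. Treatment with 1 M HCl in THF would cleave the acetal and the triethylsilyl ether, and the freed aldehyde would close the ring by the established hydrolysis-triggered intramolecular allylboration to give 16.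

2. Step 4. What may go wrong: transmetalation at the internal boron or at both boron atoms, slow turnover with the hindered diborylalkene, or erosion of enantioselectivity. Fallback, from 3 back to 6, in which the quaternary centre is made with an alkynyl nucleophile and the boron is introduced afterwards: phosphate 3 would be coupled, with the same class of chiral NHC–copper catalyst, with the alkynyl(diisobutyl)aluminium prepared from commercial triethyl(prop-2-yn-1-yloxy)silane (i-Bu2AlH, Et3N cat.) to give the enyne F5. Selective methanolysis of the triethylsilyl ether (PPTS, MeOH, 0 °C) would give the propargylic alcohol F6. Hydroxyl-directed trans-hydrostannation (Bu3SnH, [Cp*RuCl]4, CH2Cl2) would place tin on the carbinol-proximal carbon, cis to C1, giving the alkenylstannane F7. Silylation (TBDPSCl, imidazole) would give the silyl ether F8, and iododestannylation (I2, CH2Cl2, 0 °C) would give the alkenyl iodide F9 with retention. Miyaura borylation (B2pin2, PdCl2(dppf), KOAc, DMSO, 80 °C) would then give 6.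

3. Step 13. What may go wrong: loss of site selectivity between the two secondary hydroxyl groups (acylation at C5–O or at both). Fallback, from 9 and 12 back to 23, in which the ester is installed before the ring and the second hydroxyl exist: only the first stage of step 10 would be run (chiral acid, toluene, then triethanolamine work-up without aqueous acid) to isolate the hydroxy acetal F10, whose C3–OH is the only hydroxyl group. Esterification with 19 (EDC·HCl, DMAP) would give the phosphonate F11, and olefination with 22 (NaH, THF, −78 → 0 °C) would give the Z-enoate F12. Treatment with 1 M HCl in THF would then unmask the C5 aldehyde, and intramolecular allylboration would close the ring to give 23 directly.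

Further compounds
F1 | step 10 | (3S,4E)-6-[(tert-butyldiphenylsilyl)oxy]-3-ethenyl-3-methyl-5-(4,4,5,5-tetramethyl-1,3,2-dioxaborolan-2-yl)hex-4-enal | C=C[C@](C)(CC=O)/C=C(\B1OC(C)(C)C(C)(C)O1)CO[Si](c1ccccc1)(c1ccccc1)C(C)(C)C
F2 | step 10 | tert-butyl (3R,4S,6S,7E)-9-[(tert-butyldiphenylsilyl)oxy]-3-(diethoxymethyl)-6-ethenyl-4-hydroxy-6-methyl-2-methylidene-8-(4,4,5,5-tetramethyl-1,3,2-dioxaborolan-2-yl)non-7-enoate | C=C[C@](C)(C[C@H](O)[C@@H](C(=C)C(=O)OC(C)(C)C)C(OCC)OCC)/C=C(\B1OC(C)(C)C(C)(C)O1)CO[Si](c1ccccc1)(c1ccccc1)C(C)(C)C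
F3 | step 10 | triethylsilyl ether of F2 at the secondary hydroxyl | C=C[C@](C)(C[C@H](O[Si](CC)(CC)CC)[C@@H](C(=C)C(=O)OC(C)(C)C)C(OCC)OCC)/C=C(\B1OC(C)(C)C(C)(C)O1)CO[Si](c1ccccc1)(c1ccccc1)C(C)(C)C
F4 | step 10 | tert-butyl (3R,4S,6S,7E)-8-{[(tert-butyldiphenylsilyl)oxy]methyl}-3-(diethoxymethyl)-6-ethenyl-6-methyl-2-methylidene-9-(4,4,5,5-tetramethyl-1,3,2-dioxaborolan-2-yl)-4-[(triethylsilyl)oxy]non-7-enoate | C=C[C@](C)(C[C@H](O[Si](CC)(CC)CC)[C@@H](C(=C)C(=O)OC(C)(C)C)C(OCC)OCC)/C=C(\CB1OC(C)(C)C(C)(C)O1)CO[Si](c1ccccc1)(c1ccccc1)C(C)(C)C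
F5 | step 4 | tert-butyl({(3S)-3-ethenyl-3-methyl-6-[(triethylsilyl)oxy]hex-4-yn-1-yl}oxy)dimethylsilane | C=C[C@](C)(CCO[Si](C)(C)C(C)(C)C)C#CCO[Si](CC)(CC)CC
F6 | step 4 | (4S)-6-[(tert-butyldimethylsilyl)oxy]-4-ethenyl-4-methylhex-2-yn-1-ol | C=C[C@](C)(CCO[Si](C)(C)C(C)(C)C)C#CCO
F7 | step 4 | (2Z,4S)-6-[(tert-butyldimethylsilyl)oxy]-4-ethenyl-4-methyl-2-(tributylstannyl)hex-2-en-1-ol (tin cis to the quaternary carbon) | C=C[C@](C)(CCO[Si](C)(C)C(C)(C)C)/C=C(\[Sn](CCCC)(CCCC)CCCC)CO
F8 | step 4 | tert-butyldiphenylsilyl ether of F7 | C=C[C@](C)(CCO[Si](C)(C)C(C)(C)C)/C=C(\[Sn](CCCC)(CCCC)CCCC)CO[Si](c1ccccc1)(c1ccccc1)C(C)(C)C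
F9 | step 4 | tert-butyl({(3S)-6-[(tert-butyldiphenylsilyl)oxy]-3-ethenyl-5-iodo-3-methylhex-4-en-1-yl}oxy)dimethylsilane (iodine cis to the quaternary carbon) | C=C[C@](C)(CCO[Si](C)(C)C(C)(C)C)/C=C(\I)CO[Si](c1ccccc1)(c1ccccc1)C(C)(C)C
F10 | step 13 | tert-butyl (3R,4S,6S,7E)-8-{[(tert-butyldiphenylsilyl)oxy]methyl}-3-(diethoxymethyl)-6-ethenyl-4-hydroxy-6-methyl-2-methylidene-9-(4,4,5,5-tetramethyl-1,3,2-dioxaborolan-2-yl)non-7-enoate | C=C[C@](C)(C[C@H](O)[C@@H](C(=C)C(=O)OC(C)(C)C)C(OCC)OCC)/C=C(\CB1OC(C)(C)C(C)(C)O1)CO[Si](c1ccccc1)(c1ccccc1)C(C)(C)C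
F11 | step 13 | 2-(diphenoxyphosphoryl)propanoate ester of F10 at the secondary hydroxyl (both epimers at the phosphorus-bearing carbon) | C=C[C@](C)(C[C@H](OC(=O)C(C)P(=O)(Oc1ccccc1)Oc1ccccc1)[C@@H](C(=C)C(=O)OC(C)(C)C)C(OCC)OCC)/C=C(\CB1OC(C)(C)C(C)(C)O1)CO[Si](c1ccccc1)(c1ccccc1)C(C)(C)C
F12 | step 13 | (2Z)-4-(acetyloxy)-2-methylbut-2-enoate ester of F10 at the secondary hydroxyl | C=C[C@](C)(C[C@H](OC(=O)/C(C)=C\COC(C)=O)[C@@H](C(=C)C(=O)OC(C)(C)C)C(OCC)OCC)/C=C(\CB1OC(C)(C)C(C)(C)O1)CO[Si](c1ccccc1)(c1ccccc1)C(C)(C)C
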